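The red run was charged like the green flask, so its readings are the green flask's early history, and we ask what they leave open at 54 h.

| setting | red | ochre | grey | blue | green |
|---|---|---|---|---|---|
| Xa | 0.0500 M | 0.0250 M | 0.0500 M | 0.150 M | 0.0500 M |
| Xb | 0.0400 M | 0.0150 M | 0.0400 M | 0.0400 M | 0.0400 M |
| Xc | 0.00100 M | 0.00100 M | 0.00300 M | 0.00100 M | 0.00100 M |
| time |  |  |  |  | 54 h |

- red run (time / h: [Xp] / M): 0.65: 0.00403; 2.0: 0.00891; 3.7: 0.01261; 5.9: 0.01584; 8.5: 0.01759; 11: 0.01838; 15: 0.01909; 18: 0.01999
- ochre run (time / h: [Xp] / M): 0.65: 5.2 × 10⁻⁴; 2.0: 0.00242; 3.7: 0.00351; 5.9: 0.00408; 8.5: 0.00491; 11: 0.00588; 15: 0.00626; 18: 0.00672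
- grey run (time / h: [Xp] / M): 0.65: 0.00977; 2.0: 0.01942; 3.7: 0.02485; 5.9: 0.02836; 8.5: 0.03029; 11: 0.03131; 15: 0.03194; 18: 0.03242
- blue run (time / h: [Xp] / M): 0.65: 0.00679; 2.0: 0.01422; 3.7: 0.01781; 5.9: 0.02017; 8.5: 0.02077; 11: 0.02101; 15: 0.02188; 18: 0.02160

(standard deviation of a reading: 2 × 10⁻⁴ M)

1. the exponent of [Xa] in the starting rate at the charge of the red run (at the point where two percent of the Xa have become Xp) (one fixed amount of Xp, the same in the runs compared)
2. the exponent of [Xc] in the starting rate at the charge of the red run (at the point where two percent of the Xa have become Xp)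
3. Xp in the green run at 54 h, as a share of the Xa charged

- Overall: Xa + Xb -> Xp, with Xc as catalyst.
- Constant volume, constant temperature.
- The analysis sees a species whether free or bound.
- An order is taken over about fifteen percent of the charge, up and down.

1. Bound from above. Each Xp takes one Xb, so in the green flask Xb is the limiting reagent, and its charge allows 80.0% of the Xa.

2. Bound from below. Each red reading stands above the one before, and we take the green flask to pass the last of them. That reading, less two standard deviations, gives 39.2% of the Xa.

3. Tightening. The red readings at 2.0 h, 8.5 h and 15 h are evenly spaced, 6.50 h apart. The first interval gains 0.00868 M, more than the 0.00150 M of the second, and second over first is a ratio of 0.173. This gives 3.70 h, the fade time: the time in which the climb still to come shrinks by the factor e, taken as steady.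

4. Our value. Summing the shrinking gains leaves 3.13 × 10⁻⁴ M to come after 15 h, and 1.39 × 10⁻⁴ M after 18 h. Added to the last red reading, this gives 0.0201 M, or 40.3% of the Xa. Two standard deviations above it lie at 41.1%, lower than the Xb allowance, and we take that as the upper edge of our estimated bracket.

5. The forecast gave orders of 0.6 in Xa and 0.9 in Xc and 45% for the green flask, above our bracket, on the ground that “Red-type runs still creep at about 1–2×10⁻⁴ M/h at 18 h, decaying”.

6. The result. The orders are 0.75 and 1.0, and the green flask gives 39.9%, inside the bracket and 0.40 percentage points below our value.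

    Xc + Xa ⇌ Xc.Xa, settled at all times (7.560 /M)
    Xc.Xa + Xb → Xp + Xc + Xh (619.2 /M/h)
    Xc.Xa → E + Xa (0.7272 /h)
    Xb → L (0.03114 /h)

In the green flask the fall of Xc.Xa to E holds Xp down: without that step it reaches 63.3% instead of 39.9%. Between 18 h and 54 h the green flask passes 9.73 of our fade times. In the red run, one steady fade to our end value puts a quarter of the Xa at 3.59 h, and the flask reaches that point at 3.55 h.

(The earlier runs and the new flask come from a simulation for an exercise; the scatter is artificial.)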